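## Retrosynthetic overview

1. The target has a C2-symmetric (1R,2R,3R,4R) cyclobutane core: C1-CO2R up, C2-CO2R down, C3-Ar down, C4-Ar up. It carries two (R)-danshensu esters and comes from tenfold O-debenzylation of the fully benzylated diester.
2. Cutting the two ester C(O)–O bonds gives the protected 3,4-diarylcyclobutane-1,2-dicarboxylic acid and two molecules of tribenzyl (R)-danshensu. The danshensu comes from the chiral pool and its carbinol C–O bond is never broken.
3. Key disconnection: both aryl–C(ring) bonds. (1R,2R)-Cyclobutane-1,2-dicarboxylic acid acts twice as a homoenolate (β-palladated carboxylate, d3 donor) toward 3,4-bis(benzyloxy)iodobenzene. The β-carbon of a carboxyl system and the ipso carbon of ArI are both acceptor carbons in normal polarity.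
4. The cis-fused palladacycle places each aryl group cis to the carboxyl that directs it. This gives the cis/trans/cis/trans pattern, which stepwise caffeate dimerisations do not give because they favour the all-trans isomer.
5. Ring order: no ring is built. The cyclobutane comes intact from cheap racemic trans-diacid, resolved first, and all arenes are bought.

Assumption: racemic trans-cyclobutane-1,2-dicarboxylic acid, 1,2-bis(benzyloxy)benzene and natural (R)-sodium danshensu are taken as catalogue chemicals.

## Route

**Step 1**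
Reactants: 1 rac-trans-cyclobutane-1,2-dicarboxylic acid
Product: 2 (1R,2R)-cyclobutane-1,2-dicarboxylic acid
Conditions: quinine (2.0 equiv), EtOH–H2O, reflux → rt, fractional crystallisation (2–3 crops); salt split with 2 M HCl/EtOAc
Reagents that add atoms: none
Why: Classical resolution through diastereomeric salts; the two quinine salts differ in solubility, so C1 and C2 are fixed as R,R by selection, taking whichever fraction (crystals or mother liquor) carries the wanted antipode by chiral HPLC and recrystallising it to constant ee.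

**Step 2**
Reactants: 3 1,2-bis(benzyloxy)benzene
Product: 4 1,2-bis(benzyloxy)-4-iodobenzene
Conditions: NIS (1.05 equiv), TFA (10 mol %), MeCN, rt, dark
Reagents that add atoms: N-iodosuccinimide O=C1CCC(=O)N1I
Why: Electrophilic aromatic iodination; acid-activated NIS attacks only the dialkoxy-activated ring, para to one benzyloxy group, and no stereocentre is involved.

**Step 3 (key step)**
Reactants: 2 (1R,2R)-cyclobutane-1,2-dicarboxylic acid; 4 1,2-bis(benzyloxy)-4-iodobenzene (3.0 equiv)
Product: 8 (1R,2R,3R,4R)-3,4-bis[3,4-bis(benzyloxy)phenyl]cyclobutane-1,2-dicarboxylic acid, via first palladium homoenolate 5 (not isolated), via monoaryl diacid 6 (not isolated), via second palladium homoenolate 7 (not isolated)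
Conditions: Pd(OAc)2 (10 mol %), 6-[2-(pyridin-2-yl)propan-2-yl]pyridin-2(1H)-one (12 mol %), Ag2CO3 (2.0 equiv), HFIP, 90 °C, 24–36 h; aq. HCl work-up
Reagents that add atoms: none
Why: Proposed new method: each carboxylate binds divalent palladium and, with the pyridone oxygen as internal base (concerted metalation–deprotonation), cleaves the only β-methylene C–H lying cis to it, giving a cis-fused five-membered palladacycle, that is a palladium homoenolate whose normally electrophilic β-carbon is now the donor; oxidative addition of the electrophilic aryl iodide 4 to give tetravalent palladium and C–C reductive elimination with retention place each aryl group cis to its directing carboxyl, the second arylation occurs on the face anti to the first aryl group, so C3 and C4 are both set R from C1/C2, the carboxylate form protects the α-centres from epimerisation, and syn β-hydride elimination is blocked because the α-H is anti to Pd; the closest known reaction types are ligand-enabled carboxylate-directed β-methylene C(sp3)–H arylation of free aliphatic and cycloalkane acids and auxiliary-directed cyclobutane C–H arylation.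

**Step 4**
Reactants: 9 sodium (2R)-3-(3,4-dihydroxyphenyl)-2-hydroxypropanoate (sodium danshensu)
Product: 10 benzyl (2R)-3-[3,4-bis(benzyloxy)phenyl]-2-hydroxypropanoate
Conditions: BnBr (3.3 equiv), K2CO3 (2.5 equiv), DMF, argon, rt → 40 °C
Reagents that add atoms: benzyl bromide BrCc1ccccc1
Why: Williamson ether synthesis plus carboxylate O-alkylation; K2CO3 ionises only the phenols and the carboxylate is already ionic, so the secondary alcohol stays free and the (R)-centre is not touched.

**Step 5**
Reactants: 8 (1R,2R,3R,4R)-3,4-bis[3,4-bis(benzyloxy)phenyl]cyclobutane-1,2-dicarboxylic acid; 10 benzyl (2R)-3-[3,4-bis(benzyloxy)phenyl]-2-hydroxypropanoate (2.3 equiv)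
Product: 12 bis{(2R)-1-(benzyloxy)-3-[3,4-bis(benzyloxy)phenyl]-1-oxopropan-2-yl} (1R,2R,3R,4R)-3,4-bis[3,4-bis(benzyloxy)phenyl]cyclobutane-1,2-dicarboxylate, via monoester 11 (not isolated)
Conditions: DCC (2.4 equiv), DMAP (0.2 equiv), CH2Cl2, 0 °C → rt
Reagents that add atoms: none
Why: Steglich esterification; the carbinol C–O bond is not broken so both side-chain centres stay R, and DMAP acyl transfer at or below rt outruns enolisation, so the four ring centres are kept.

**Step 6**
Reactants: 12 the decabenzyl diester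
Product: 13 (2R,2'R)-2,2'-{[(1R,2R,3R,4R)-3,4-bis(3,4-dihydroxyphenyl)cyclobutane-1,2-dicarbonyl]bis(oxy)}bis[3-(3,4-dihydroxyphenyl)propanoic acid] (CNP0163929.1)
Conditions: H2 (1 atm), 10% Pd/C, THF–EtOH (1:1), rt; filtration under argon, reversed-phase purification (0.1% HCO2H)
Reagents that add atoms: none
Why: Catalytic hydrogenolysis cleaves the eight aryl benzyl ethers and two benzyl esters at their benzylic C–O bonds, while the homobenzylic acyloxy esters and the cyclobutane are inert at 1 atm and rt, and no stereocentre takes part.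

## Compound list

1 | rac-trans-cyclobutane-1,2-dicarboxylic acid (1:1 mixture of both enantiomers) | O=C(O)[C@H]1[C@H](C(=O)O)CC1.O=C(O)[C@@H]1[C@@H](C(=O)O)CC1 | starting material
2 | (1R,2R)-cyclobutane-1,2-dicarboxylic acid | O=C(O)[C@H]1[C@H](C(=O)O)CC1 | intermediate
3 | 1,2-bis(benzyloxy)benzene | C(Oc1ccccc1OCc1ccccc1)c1ccccc1 | starting material
4 | 1,2-bis(benzyloxy)-4-iodobenzene | Ic1ccc(OCc2ccccc2)c(OCc2ccccc2)c1 | intermediate
5 | first palladium homoenolate: five-membered O,C-palladacycle of 2, Pd on the ring carbon next to and cis to the bound carboxylate (ancillary ligand omitted) | O=C(O2)[C@H]1[C@H](C(=O)O)C[C@H]1[Pd]2 | intermediate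
6 | (1R,2R,3R)-3-[3,4-bis(benzyloxy)phenyl]cyclobutane-1,2-dicarboxylic acid (aryl cis to the C2 carboxyl) | O=C(O)[C@H]1[C@H](C(=O)O)C[C@H]1c1ccc(OCc2ccccc2)c(OCc2ccccc2)c1 | intermediate
7 | second palladium homoenolate: five-membered O,C-palladacycle of 6 at the remaining CH2, Pd cis to the second carboxylate and trans to the aryl group (ancillary ligand omitted) | O=C(O)[C@H]1[C@H](C(=O)O2)[C@H]([Pd]2)[C@H]1c1ccc(OCc2ccccc2)c(OCc2ccccc2)c1 | intermediate
8 | (1R,2R,3R,4R)-3,4-bis[3,4-bis(benzyloxy)phenyl]cyclobutane-1,2-dicarboxylic acid | O=C(O)[C@H]1[C@H](C(=O)O)[C@H](c2ccc(OCc3ccccc3)c(OCc3ccccc3)c2)[C@H]1c1ccc(OCc2ccccc2)c(OCc2ccccc2)c1 | intermediate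
9 | sodium (2R)-3-(3,4-dihydroxyphenyl)-2-hydroxypropanoate | O[C@H](Cc1ccc(O)c(O)c1)C(=O)[O-].[Na+] | starting material
10 | benzyl (2R)-3-[3,4-bis(benzyloxy)phenyl]-2-hydroxypropanoate | O[C@H](Cc1ccc(OCc2ccccc2)c(OCc2ccccc2)c1)C(=O)OCc1ccccc1 | intermediate
11 | monoester of 8 with one molecule of 10 (ring 1R,2R,3R,4R; side chain R) | O=C(O[C@H](Cc1ccc(OCc2ccccc2)c(OCc2ccccc2)c1)C(=O)OCc1ccccc1)[C@H]1[C@H](C(=O)O)[C@H](c2ccc(OCc3ccccc3)c(OCc3ccccc3)c2)[C@H]1c1ccc(OCc2ccccc2)c(OCc2ccccc2)c1 | intermediate
12 | decabenzyl-protected target (ring 1R,2R,3R,4R; both side chains R) | O=C(O[C@H](Cc1ccc(OCc2ccccc2)c(OCc2ccccc2)c1)C(=O)OCc1ccccc1)[C@H]1[C@H](C(=O)O[C@H](Cc2ccc(OCc3ccccc3)c(OCc3ccccc3)c2)C(=O)OCc2ccccc2)[C@H](c2ccc(OCc3ccccc3)c(OCc3ccccc3)c2)[C@H]1c1ccc(OCc2ccccc2)c(OCc2ccccc2)c1 | intermediate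
13 | CNP0163929.1 | O=C(O[C@H](Cc1ccc(O)c(O)c1)C(=O)O)[C@H]1[C@H](C(=O)O[C@H](Cc2ccc(O)c(O)c2)C(=O)O)[C@H](c2ccc(O)c(O)c2)[C@H]1c1ccc(O)c(O)c1 | target

## Step count and risks

Total step count: 6.
Longest linear sequence: 4 steps (steps 1, 3, 5 and 6, that is 1 → 2 → 8 → 12 → 13).

**Step 3 (double free-acid arylation).**
- Risk: the weakly coordinating α-H diacid may sequester palladium as a dicarboxylate. The reaction may also stop at 6.
- Fallback, from 2 back to 8: install a strong bidentate auxiliary.
  - Carbodiimide coupling of 2 with 8-aminoquinoline gives (1R,2R)-N1,N2-di(quinolin-8-yl)cyclobutane-1,2-dicarboxamide F1.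
  - Pd(OAc)2/AgOAc with 4 in tert-amyl alcohol at 100 °C proceeds through N,N-chelated palladium homoenolates under the same cis rule. It gives (1R,2R,3R,4R)-3,4-bis[3,4-bis(benzyloxy)phenyl]-N1,N2-di(quinolin-8-yl)cyclobutane-1,2-dicarboxamide F2.
  - Boc2O/DMAP gives the bis(N-Boc) imide F3.
  - LiOH/H2O2 in THF–H2O at 0 °C releases 8.

**Step 5 (double esterification).**
- Risk: each carboxyl is flanked by a cis aryl group and the alcohol is a weakly nucleophilic α-hydroxy ester. N-acylurea formation or epimerisation toward the all-trans isomer through the activated acyl species is possible.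
- Fallback, from 10 back to 12: avoid acyl activation and use the carboxylate as the nucleophile.
  - Appel bromination of 10 (PPh3, CBr4, CH2Cl2, 0 °C, inversion) gives benzyl (2S)-2-bromo-3-[3,4-bis(benzyloxy)phenyl]propanoate F4.
  - The dicaesium salt of 8 (Cs2CO3, DMF, 0 °C → rt) displaces the bromide of F4 with a second inversion. Both side-chain centres are restored as R and the product is 12.

**Step 6 (tenfold hydrogenolysis).**
- Risk: partly deprotected intermediates may precipitate on the catalyst. The strained, doubly benzylic C3–C4 bond could be opened reductively.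
- Fallback, from 12 back to 13: non-reductive debenzylation by benzyl-cation transfer. BCl3 with pentamethylbenzene as cation scavenger (CH2Cl2, −78 → 0 °C, MeOH quench) removes the ether and ester benzyl groups without H2 or metal. No new isolable compound is made.

## Further compounds

F1 | step 3 | (1R,2R)-N1,N2-di(quinolin-8-yl)cyclobutane-1,2-dicarboxamide | O=C(Nc1cccc2cccnc12)[C@H]1[C@H](C(=O)Nc2cccc3cccnc23)CC1
F2 | step 3 | (1R,2R,3R,4R)-3,4-bis[3,4-bis(benzyloxy)phenyl]-N1,N2-di(quinolin-8-yl)cyclobutane-1,2-dicarboxamide | O=C(Nc1cccc2cccnc12)[C@H]1[C@H](C(=O)Nc2cccc3cccnc23)[C@H](c2ccc(OCc3ccccc3)c(OCc3ccccc3)c2)[C@H]1c1ccc(OCc2ccccc2)c(OCc2ccccc2)c1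
F3 | step 3 | bis(N-Boc) imide of F2 | O=C(N(C(=O)OC(C)(C)C)c1cccc2cccnc12)[C@H]1[C@H](C(=O)N(C(=O)OC(C)(C)C)c2cccc3cccnc23)[C@H](c2ccc(OCc3ccccc3)c(OCc3ccccc3)c2)[C@H]1c1ccc(OCc2ccccc2)c(OCc2ccccc2)c1
F4 | step 5 | benzyl (2S)-2-bromo-3-[3,4-bis(benzyloxy)phenyl]propanoate | Br[C@@H](Cc1ccc(OCc2ccccc2)c(OCc2ccccc2)c1)C(=O)OCc1ccccc1
F0 | step 6 | none | none
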